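**Plan** (longipinane numbering: C1 ketone, C2 CH2, C3 CH–CH3, cyclobutane C4–C5–C11–C10, C6 C(CH3)2, C7–C9 acyloxy carbons, C10 quaternary C–CH3)

1. Cuts: the three angelate C–O bonds; then C5–C11 and C3–C4 together, back to a cyclohept-5-ene (C4=C5) whose quaternary C10 carries the chain C11(=N2)–C1(=O)–C2H2–C3HBr–CH3; then C10–C11 (Claisen rearrangement of a C5–O allyl vinyl ether); then the seven-membered ring, back to 3-methylfuran and a dimethyl-oxyallyl cation, (4+3).
2. Enabling feature: the ketone chain C1–C2–C3 bridges the 1,3-positions C11 and C4 of the cyclobutane C4–C5–C11–C10, so the C4···C11 diagonal is a latent bicyclo[1.1.0]butane bond. C11 (α to the ketone) can be a metal-carbene carbon that adds across C4=C5, and C3 (β′ to the ketone) a radical that reopens the C4–C11 bond.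
3. Ring order forward: seven-membered ring first ((4+3), then opening of the oxygen bridge); cyclobutane and cyclohexanone together in the key step.
4. Stereochemistry: C7 from a catalyst-controlled CBS reduction of an achiral dienedione; C8 and C9 by osmylation anti to C7–OH; a second CBS reduction sets a carbinol (the later C5) whose chirality the suprafacial Claisen shift relays to C10.
5. C10 then forces C4, C5 and C11 (only one topology is possible) and its methyl group steers the C3 methyl group.

Key step: step 13

Assumption: in both CBS reductions (steps 4 and 7) the fully substituted C(CH3)2 carbon acts as the large group; if the alkenyl side dominates, the (R)-catalyst is used instead.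

Step 1
Reactants: 1 3-methylfuran; 2 3-bromo-3-methylbutan-2-one
Product: 3 rac-(1R,5R)-2,2,6-trimethyl-8-oxabicyclo[3.2.1]oct-6-en-3-one
Conditions: Et3N, CF3CH2OH, 0 → 23 °C (1 in excess)
Reagents that add atoms: none
Why: loss of HBr gives the 1,1-dimethyl-2-oxyallyl cation, which adds to the furan in a (4+3) cycloaddition in which the CH2 terminus should bond to the more nucleophilic furan C2 and the hindered C(CH3)2 terminus to the unsubstituted C5, the cis oxygen bridge being the only possible relative configuration (racemic product).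

Step 2
Reactants: 3
Product: 4 rac-6-hydroxy-4,7,7-trimethylcyclohepta-2,4-dien-1-one
Conditions: LiN(SiMe3)2, THF, −78 → −20 °C; AcOH
Reagents that add atoms: none
Why: the ketone has a single enolisable CH2, and its enolate expels the β-oxygen of the bridge (E1cB ring opening) to give the dienone and the allylic alcohol.

Step 3
Reactants: 4
Product: 5 2,2,5-trimethylcyclohepta-4,6-diene-1,3-dione
Conditions: Dess–Martin periodinane, CH2Cl2, 23 °C
Reagents that add atoms: none
Why: Dess–Martin oxidation of the secondary allylic alcohol gives an achiral dienedione, which erases the racemic stereocentre so that a catalyst can set the absolute configuration.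

Step 4
Reactants: 5
Product: 6 (6R)-6-hydroxy-3,7,7-trimethylcyclohepta-2,4-dien-1-one
Conditions: (S)-2-methyl-CBS-oxazaborolidine (20 mol %), catecholborane (1 equiv), PhMe, −78 °C
Reagents that add atoms: none
Why: Corey–Bakshi–Shibata reduction should take the more electrophilic carbonyl (the one whose enone β-carbon is unsubstituted, the other being deactivated by the β-methyl group) and deliver hydride to the face that gives the R carbinol.

Step 5
Reactants: 6
Product: 7 (4S,5S,6S)-4,5,6-trihydroxy-3,7,7-trimethylcyclohept-2-en-1-one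
Conditions: OsO4 (2 mol %), N-methylmorpholine N-oxide, acetone/H2O, 0 → 23 °C
Reagents that add atoms: osmium tetroxide, O=[Os](=O)(=O)=O (regenerated by N-methylmorpholine N-oxide, C[N+]1([O-])CCOCC1)
Why: catalytic osmylation attacks the electron-richer γ,δ-alkene of the dienone and approaches anti to the allylic hydroxyl, so the new cis-diol is trans to that hydroxyl.

Step 6
Reactants: 7
Product: 8 (1S,2S,3S)-4,7,7-trimethyl-6-oxocyclohept-4-ene-1,2,3-triyl triacetate
Conditions: Ac2O, pyridine, DMAP (cat.), CH2Cl2, 23 °C
Reagents that add atoms: acetic anhydride, CC(=O)OC(C)=O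
Why: DMAP-catalysed acylation gives acetates, which tolerate the later acid, heat, carbenoid and radical steps and deactivate the adjacent C–H bonds toward carbene insertion.

Step 7
Reactants: 8
Product: 9 (1S,2S,3S,6R)-6-hydroxy-4,7,7-trimethylcyclohept-4-ene-1,2,3-triyl triacetate
Conditions: (S)-2-methyl-CBS-oxazaborolidine (20 mol %), catecholborane, PhMe, −40 °C
Reagents that add atoms: none
Why: Corey–Bakshi–Shibata 1,2-reduction with the same catalyst sense as in step 4 should give the R allylic alcohol, with the hydroxyl cis to the two neighbouring diol acetates and trans to the neopentyl acetate.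

Step 8
Reactants: 10 (E)-but-2-enal; 11 ethynylmagnesium bromide
Product: 12 rac-(E)-hex-4-en-1-yn-3-ol
Conditions: THF, −78 → 0 °C; NH4Cl (aq)
Reagents that add atoms: none
Why: Grignard 1,2-addition of the alkynyl nucleophile to the enal.

Step 9
Reactants: 12
Product: 13 (E)-hex-4-en-1-yn-3-one
Conditions: Dess–Martin periodinane, CH2Cl2, 0 °C (used as a solution)
Reagents that add atoms: none
Why: Dess–Martin oxidation of the doubly activated alcohol gives the cross-conjugated ynone.

Step 10
Reactants: 9; 13
Product: 15 (4E)-3-oxo-2-[(1R,5S,6R,7S)-5,6,7-triacetoxy-1,4,4-trimethylcyclohept-2-en-1-yl]hex-4-enal, via vinyl ether 14 (not isolated)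
Conditions: 13 (1.5 equiv), PMe3 (10 mol %), CH2Cl2, 0 °C; evaporate; o-xylene, 160 °C, sealed tube
Reagents that add atoms: none
Why: phosphine-catalysed oxa-Michael addition to the ynone terminus and then a Claisen rearrangement whose [3,3] shift is suprafacial across the ring allyl unit, so the quaternary carbon is formed on the face that carried the C–O bond (1,3-chirality transfer), and the formyl group that arrives with it marks the future diazo carbon.

Step 11
Reactants: 15
Product: 16 5-bromo-3-oxo-2-[(1R,5S,6R,7S)-5,6,7-triacetoxy-1,4,4-trimethylcyclohept-2-en-1-yl]hexanal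
Conditions: HBr (33 % in AcOH), CH2Cl2, −20 → 0 °C
Reagents that add atoms: hydrogen bromide, Br
Why: conjugate (Michael-type) hydrobromination of the enone, which leaves the hindered ring alkene and the acetates alone; the C–Br centre needs no control because it becomes a radical.

Step 12
Reactants: 16
Product: 17 (1S,2R,3S,4R)-4-(4-bromo-1-diazo-2-oxopentyl)-4,7,7-trimethylcyclohept-5-ene-1,2,3-triyl triacetate
Conditions: MsN3, 2,6-lutidine, MeCN, 0 °C
Reagents that add atoms: methanesulfonyl azide, CS(=O)(=O)N=[N+]=[N-]
Why: Regitz deformylative diazo transfer reacts only at the formyl-activated carbon, so the diazo group is placed between the quaternary carbon and the ketone, and a pyridine base is enough for the acidic formyl ketone while sparing the β-bromo ketone.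

Step 13
Reactants: 17
Product: 19 (3R,4S,5S,7S,8R,9S,10R,11R)-7,8,9-triacetoxylongipinan-1-one, via bicyclobutane 18 (not isolated)
Conditions: Rh2(O2CCMe3)4 (1 mol %), PhH, 23 °C (slow addition of 17); then Bu3SnH, AIBN, 80 °C (syringe pump)
Reagents that add atoms: none
Why: Proposed new method: Rh2(O2CCMe3)4 converts the diazo group of 17 into a carbene at C11 that adds across the neighbouring ring alkene C4=C5 (intramolecular cyclopropanation of an allyl-tethered α-diazo carbonyl compound, the established entry to bicyclo[1.1.0]butanes), which forms C5–C11 and gives 18 with a strained central C4–C11 bond. Bu3Sn• then abstracts bromine, and the secondary C3 radical, a localized sp3 radical on a flexible two-carbon tether, attacks bridgehead C4 on the convex face while the C4–C11 bond breaks; the resulting C11 bridgehead radical takes hydrogen from Bu3SnH. The closest known reaction types are Giese-type strain-release additions of alkyl radicals to acyl bicyclobutanes (intermolecular) and one-pot bicyclobutanation–ring-opening sequences; the untested element is delivery of the radical from the acyl side chain to forge a bicyclo[3.1.1]heptanone. The cyclobutane is closed by [2+1] carbene addition (two fused cyclopropanes, of which one C–C bond is reopened), and the cyclohexanone by radical substitution at a σ-bond through a five-membered array C3–C2–C1–C11–C4, which ends as a 1,3-bridge across the cyclobutane. C10 fixes the face of carbene addition, and because the seven-membered ring must span the two wing carbons on the concave side and the ketone chain the convex side, C4, C5 and C11 can only arise as shown; at C3 the methyl group should turn away from the exo methyl group on C10. The step needs cyclopropanation to beat C–H insertion and ylide formation (favoured by the allylic proximity of the alkene, the lack of a migrating β-hydrogen at C10 and the deactivating acetates) and cyclisation to beat reduction of the C3 radical (favoured by slow addition of Bu3SnH and the large strain release).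

Step 14
Reactants: 19
Product: 20 (3R,4S,5S,7S,8R,9S,10R,11R)-7,8,9-trihydroxylongipinan-1-one
Conditions: K2CO3 (cat.), MeOH, 23 °C
Reagents that add atoms: none
Why: base-catalysed transesterification removes the acetates, and no centre can epimerise because the ketone's only stereogenic α-carbon is a bridgehead.

Step 15
Reactants: 20; 21 angelic acid (in excess; the source of all three angeloyl groups)
Product: 22 (3R,4S,5S,7S,8R,9S,10R,11R)-7,8,9-tris(angeloyloxy)longipinan-1-one (target)
Conditions: 21 (7 equiv), 2,4,6-Cl3C6H2COCl (3.5 equiv), Et3N (8 equiv), PhMe, 23 °C; then 20, 80 °C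
Reagents that add atoms: angelic anhydride, C/C=C(/C)C(=O)OC(=O)/C(C)=C\C (formed in the flask from 21 and 2,4,6-trichlorobenzoyl chloride; three equivalents react, each passing one angeloyl group to one hydroxyl of 20)
Why: Yamaguchi-type esterification in which two molecules of angelic acid per molecule of the hindered aroyl chloride give angelic anhydride (angelate attacks the unhindered carbonyl of the first-formed mixed anhydride), which then acylates the three secondary hydroxyl groups one after another, each anhydride passing on one angeloyl group and releasing one angelic acid; no nucleophilic amine catalyst is present, so the Z geometry should be kept, and no stereocentre of 20 is touched.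

**Compound list**

1 | 3-methylfuran | Cc1ccoc1 | starting material
2 | 3-bromo-3-methylbutan-2-one | CC(=O)C(C)(C)Br | starting material
3 | rac-(1R,5R)-2,2,6-trimethyl-8-oxabicyclo[3.2.1]oct-6-en-3-one (one enantiomer drawn) | CC1=C[C@H]2O[C@@H]1CC(=O)C2(C)C | intermediate
4 | rac-6-hydroxy-4,7,7-trimethylcyclohepta-2,4-dien-1-one | CC1=CC(O)C(C)(C)C(=O)C=C1 | intermediate
5 | 2,2,5-trimethylcyclohepta-4,6-diene-1,3-dione | CC1=CC(=O)C(C)(C)C(=O)C=C1 | intermediate
6 | (6R)-6-hydroxy-3,7,7-trimethylcyclohepta-2,4-dien-1-one | O=C1C=C(C)C=C[C@@H](O)C1(C)C | intermediate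
7 | (4S,5S,6S)-4,5,6-trihydroxy-3,7,7-trimethylcyclohept-2-en-1-one | O=C1C=C(C)[C@H](O)[C@H](O)[C@@H](O)C1(C)C | intermediate
8 | (1S,2S,3S)-4,7,7-trimethyl-6-oxocyclohept-4-ene-1,2,3-triyl triacetate | O=C1C=C(C)[C@H](OC(C)=O)[C@H](OC(C)=O)[C@@H](OC(C)=O)C1(C)C | intermediate
9 | (1S,2S,3S,6R)-6-hydroxy-4,7,7-trimethylcyclohept-4-ene-1,2,3-triyl triacetate | O[C@@H]1C=C(C)[C@H](OC(C)=O)[C@H](OC(C)=O)[C@@H](OC(C)=O)C1(C)C | intermediate
10 | (E)-but-2-enal | C/C=C/C=O | starting material
11 | ethynylmagnesium bromide | C#C[Mg]Br | starting material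
12 | rac-(E)-hex-4-en-1-yn-3-ol | C/C=C/C(O)C#C | intermediate
13 | (E)-hex-4-en-1-yn-3-one | C/C=C/C(=O)C#C | intermediate
14 | (1S,2S,3S,6R)-4,7,7-trimethyl-6-{[(1E,4E)-3-oxohexa-1,4-dien-1-yl]oxy}cyclohept-4-ene-1,2,3-triyl triacetate | C/C=C/C(=O)/C=C/O[C@@H]1C=C(C)[C@H](OC(C)=O)[C@H](OC(C)=O)[C@@H](OC(C)=O)C1(C)C | intermediate
15 | (4E)-3-oxo-2-[(1R,5S,6R,7S)-5,6,7-triacetoxy-1,4,4-trimethylcyclohept-2-en-1-yl]hex-4-enal (C2 epimers and enol form) | C/C=C/C(=O)C(C=O)[C@@]1(C)C=CC(C)(C)[C@H](OC(C)=O)[C@@H](OC(C)=O)[C@H]1OC(C)=O | intermediate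
16 | 5-bromo-3-oxo-2-[(1R,5S,6R,7S)-5,6,7-triacetoxy-1,4,4-trimethylcyclohept-2-en-1-yl]hexanal (epimers at C2 and C5) | CC(Br)CC(=O)C(C=O)[C@@]1(C)C=CC(C)(C)[C@H](OC(C)=O)[C@@H](OC(C)=O)[C@H]1OC(C)=O | intermediate
17 | (1S,2R,3S,4R)-4-(4-bromo-1-diazo-2-oxopentyl)-4,7,7-trimethylcyclohept-5-ene-1,2,3-triyl triacetate (both C–Br epimers) | CC(Br)CC(=O)C(=[N+]=[N-])[C@@]1(C)C=CC(C)(C)[C@H](OC(C)=O)[C@@H](OC(C)=O)[C@H]1OC(C)=O | intermediate
18 | 1-(3-bromobutanoyl)-2,6,6-trimethyltricyclo[5.1.0.0^2,8]octane-3,4,5-triyl triacetate (bicyclobutane; the seven-membered ring spans the two wing carbons) | CC(Br)CC(=O)[C@@]12[C@H]3[C@@H]1C(C)(C)[C@H](OC(C)=O)[C@@H](OC(C)=O)[C@@H](OC(C)=O)[C@@]23C | intermediate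
19 | (3R,4S,5S,7S,8R,9S,10R,11R)-7,8,9-triacetoxylongipinan-1-one | CC(=O)O[C@@H]1[C@@H](OC(C)=O)C(C)(C)[C@H]2[C@@H]3[C@H](C)CC(=O)[C@H]2[C@]3(C)[C@@H]1OC(C)=O | intermediate
20 | (3R,4S,5S,7S,8R,9S,10R,11R)-7,8,9-trihydroxylongipinan-1-one | O[C@@H]1[C@@H](O)C(C)(C)[C@H]2[C@@H]3[C@H](C)CC(=O)[C@H]2[C@]3(C)[C@@H]1O | intermediate
21 | angelic acid, (Z)-2-methylbut-2-enoic acid | C/C=C(/C)C(O)=O | starting material
22 | (3R,4S,5S,7S,8R,9S,10R,11R)-7,8,9-tris(angeloyloxy)longipinan-1-one | C/C=C(/C)C(=O)O[C@@H]1[C@@H](OC(=O)/C(C)=C\C)C(C)(C)[C@H]2[C@@H]3[C@H](C)CC(=O)[C@H]2[C@]3(C)[C@@H]1OC(=O)/C(C)=C\C | target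

**Step count:** 15 steps in total; longest linear sequence 13 steps (steps 1–7 and 10–15).

**Steps most likely to fail**

Step 13. The carbene may insert into a C–H bond or form a carbonyl ylide with an acetate instead of cyclopropanating. The C3 radical may also be reduced before it reaches C4, or the side-on attack on the central bond may be too slow, so that only an uncyclised ketone is formed. Fallback, from 17 back to 19: the rhodium step is run alone and 18 is isolated. HBr (1 equiv, CH2Cl2, −78 °C) then opens the central bond in the known polar sense (H at the acyl-bearing carbon, Br at the other bridgehead) to give the dibromide F1. Et3N removes HBr from the side chain only (E1cB) and lets the acyl-bearing carbon settle with the acyl group anti to the four-carbon bridge, giving the bromo enone F2. Bu3SnH/AIBN then generates the cyclobutyl radical, which closes on the enone β-carbon in a 6-endo Giese cyclisation to return 19; here the enone geometry, not a free radical, sets C3, and the C3 epimers would be separated.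

Step 10. Addition of the neopentyl alcohol to the ynone may be sluggish, and the acceptor-substituted vinyl ether may need temperatures at which acetyl migration or loss of acetic acid competes with the [3,3] shift. Fallback, from 9 back to 15: acid-catalysed exchange with 2-methoxypropene and Claisen rearrangement of the isopropenyl ether (PPTS, xylene, 140 °C) gives the methyl ketone F3. Its kinetic enolate (LiN(SiMe3)2, −78 °C) and acetaldehyde give the aldol F4, and MsCl/Et3N then DBU gives the E enone F5. C-formylation of the remaining α-methylene (LiN(SiMe3)2, 2,2,2-trifluoroethyl formate, −78 °C) returns 15.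

Step 15. Acylation of the C7 and C9 hydroxyls, each next to a quaternary carbon, may stay incomplete, and forcing conditions may isomerise the angeloyl donor from Z to E. Fallback, from 20 back to 22: DCC/DMAP esterification with 2-[bis(2,2,2-trifluoroethoxy)phosphoryl]propanoic acid gives the tris(phosphonopropanoate) F6. A Still–Gennari olefination with acetaldehyde (KN(SiMe3)2, 18-crown-6, THF, −78 °C) then builds the three Z-enoates on the molecule and returns 22.

**Further compounds**

F1 | step 13 | 7-bromo-8-(3-bromobutanoyl)-1,5,5-trimethylbicyclo[4.1.1]octane-2,3,4-triyl triacetate (acyl group anti to the four-carbon bridge; epimers at both C–Br carbons) | CC(Br)CC(=O)[C@@H]1[C@@H]2C(Br)[C@@]1(C)[C@H](OC(C)=O)[C@H](OC(C)=O)[C@@H](OC(C)=O)C2(C)C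
F2 | step 13 | 7-bromo-8-[(E)-but-2-enoyl]-1,5,5-trimethylbicyclo[4.1.1]octane-2,3,4-triyl triacetate | C/C=C/C(=O)[C@@H]1[C@@H]2C(Br)[C@@]1(C)[C@H](OC(C)=O)[C@H](OC(C)=O)[C@@H](OC(C)=O)C2(C)C
F3 | step 10 | 4,7,7-trimethyl-4-(2-oxopropyl)cyclohept-5-ene-1,2,3-triyl triacetate (ring configuration as in 17) | CC(=O)C[C@@]1(C)C=CC(C)(C)[C@H](OC(C)=O)[C@@H](OC(C)=O)[C@H]1OC(C)=O
F4 | step 10 | 4-(4-hydroxy-2-oxopentyl)-4,7,7-trimethylcyclohept-5-ene-1,2,3-triyl triacetate | CC(O)CC(=O)C[C@@]1(C)C=CC(C)(C)[C@H](OC(C)=O)[C@@H](OC(C)=O)[C@H]1OC(C)=O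
F5 | step 10 | 4,7,7-trimethyl-4-[(E)-2-oxopent-3-en-1-yl]cyclohept-5-ene-1,2,3-triyl triacetate | C/C=C/C(=O)C[C@@]1(C)C=CC(C)(C)[C@H](OC(C)=O)[C@@H](OC(C)=O)[C@H]1OC(C)=O
F6 | step 15 | 7,8,9-tris{2-[bis(2,2,2-trifluoroethoxy)phosphoryl]propanoyloxy}longipinan-1-one | CC(C(=O)O[C@@H]1[C@@H](OC(=O)C(C)P(=O)(OCC(F)(F)F)OCC(F)(F)F)C(C)(C)[C@H]2[C@@H]3[C@H](C)CC(=O)[C@H]2[C@]3(C)[C@@H]1OC(=O)C(C)P(=O)(OCC(F)(F)F)OCC(F)(F)F)P(=O)(OCC(F)(F)F)OCC(F)(F)F
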